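Compound numbers are those of the step list. Ring atoms carry the numbering of the target throughout: ring A is C1, C2, C3, C4, C5, C9 and ring B is C1, C8, C7, C6, C5, C9. Prenyl is 3-methylbut-2-enyl and geranyl is (2E)-3,7-dimethylocta-2,6-dienyl.

## The problem

Target 30 is a bicyclo[3.3.1]nonane in which ring A is an enolized 2,4-dione with a 3-hydroxybenzoyl group on C3, ring B is carbocyclic, and C9 is the bridging ketone common to both. Both bridgeheads are quaternary and prenylated, and C1 is also bonded to the gem-dimethyl carbon C8, so two adjacent quaternary carbons have to be made. Of the three stereocentres, C1 and C5 are locked to each other by the one-carbon bridge, so only their absolute sense must be chosen, while C7 carries the geranyl chain endo, on the face of ring B that also holds the C2–C3–C4 bridge, with H-7 exo. A rigid bicycle whose concave face is closed by ring A can set C7 by substrate control, whereas C7 cannot easily control the bridgeheads. Four trisubstituted alkenes exclude strong protic acid, electrophilic oxidants, ozonolysis and unselective hydrogenation; the β-triketone is open to retro-Claisen cleavage and to acid-induced cyclization of a prenyl group onto its enol oxygen; the phenol must be masked during carbanion chemistry. The enabling feature is that ring A, read as C1–C2(O)=C3–C4–C5=C9(O), is a 2,6-dioxygenated cyclohexa-2,5-diene with a local mirror plane through C1 and C4, so the C2=C3 and C9=C5 enol ethers are enantiotopic in an achiral resorcinol-derived precursor. The chain C8–C7–C6 on C1 then only has to be tied to C5, and joining C6 to C5 on one enol ether makes ring B, both bridgehead stereocentres and the bridging ketone together.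

## Retrosynthesis

**30 to 29.** No skeletal bond is cut. The triketone is held as its C2 methyl enol ether and the phenol as a silyl ether, so that ring A can be lithiated and acylated. Both groups are chosen to fall to hydroxide in a single final operation, the only treatment the four alkenes must then survive.

**29 to 25 and 28.** The C3–aroyl bond is cut. Acylating a free trione would give O-acyl products, and building the arene on the core would add steps to reach a ring that is commercial. Compound 25 lacks the arene; 28 comes in two steps from 26 through 27. The forward step needs selective metallation of C3, which is the only acidic C–H once C5 is quaternary.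

**25 to 18 and 23.** The C1'–C2' bond of the geranyl chain is cut, and the C7–H bond is traced back to an exocyclic C7 methylene. Cutting C7–C1' instead would require a nucleophilic or electrophilic C7 with no activating group next to it, and hydrogenating a C7 alkene that already bears the chain could not be selective among four trisubstituted alkenes. Compound 18 has no C7 stereocentre and 23 brings the E alkene ready-made. The borane must choose the only 1,1-disubstituted alkene and the exo face.

**18 to 17 and 3.** The C5–prenyl bond is cut. This alkylation has to follow removal of the C7 ketone, whose C6 hydrogens are far more acidic than H-5. It is placed before the borane step so that C9 is then flanked by two quaternary carbons and inert. The forward step is a bridgehead lithiation between the C4 and C9 carbonyls.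

**17 to 14 by way of 16 and 15.** The exocyclic C7=CH2 bond is traced to the C7 ketone. Direct methylenation cannot be relied on to tell the C7 ketone from the C9 ketone. Enolization can, because C9 has only a quaternary carbon and a bridgehead beside it. The C7 enol triflate 15 is therefore coupled to a silylmethyl group (16), and protonation at C6 moves the double bond out of the ring (17).

**14 to 13.** The C4 carbonyl is removed to leave the methyl enol ether of 13. The oxidation is placed at the stage where a single prenyl group competes, and it is needed early because the C4 carbonyl later acidifies both H-5 and H-3.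

**13 to 11 by way of 12.** The C5–C6 bond is cut; this is the key disconnection. Restoring the C6–C9 bond and a methoxy group on C9 gives the donor–acceptor cyclopropane 12, and removing the cyclopropane gives the achiral diazo ketone 11. All chirality of the route starts here, and the precursor has no stereocentre at all. The forward step needs a chiral catalyst to pick one of two enantiotopic enol ethers, and an opening of 12 that spares the second enol ether.

**11 to 6.** The C6–C7 bond is cut, with C6 coming from a one-carbon diazo donor and the carboxylate 9, which is the deallylated form of ester 8. The two C8–CH3 bonds are cut next, so that 8 goes back to 6. The allyl ester is chosen because it is cleaved at oxygen and not at the crowded carbonyl.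

**6 to 1.** The C1–C8 and C1–prenyl bonds are cut, which leads through 4 to the Birch diene 2 and to 1, with 5 and 3 as electrophiles. Both bonds form at the carbon between the two enol ethers, the one position that a strong base metallates.

**Side branches.** 23 is traced through enyne 21 to ketone 19 (carbometallation fixes the E geometry), and 28 through 27 to 26.

## Roads not taken

Alternative 1: Ring B is cut at C1–C8 and C6–C7. Diene A1 and dienophile A2 would combine under a chiral Cu(SbF6)2–bis(oxazoline) Lewis acid (divalent copper) to give cyclohexene A3.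
- Merits: the step is convergent and catalytic. It sets C7 directly with the carbon that becomes C1' already attached, and leaves a silyl enol ether between C5 and C9 for a later ring A annulation. In this respect it is better than the chosen plan, which spends four steps (9, 10, 11 and 15) on C7.
- Weak points: A2 is β,β-disubstituted and must form a bond to the future quaternary C8, a notoriously slow dienophile class. Only C7 is set. Ring A would then have to be annulated cis to the C7 substituent to reach the endo series, which is the more hindered face of A3. The C1 prenyl group would still have to go onto a bridgehead beside the gem-dimethyl carbon.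
- Comparison: the chosen plan sets against this that step 7 fixes both bridgeheads, the bridging ketone and the ring A oxygen at C2 at once, and that the bicycle then delivers the endo C7 configuration through its open exo face.

Alternative 2: The arene is cut at two C–C bonds. Ynone A4 and furan A5 would give the bridged adduct A6 under Me2AlCl, and Sc(OTf)3 would isomerize A6 to the phenol A7.
- Merits: no phenol protecting group is needed and the aryl ketone could be varied late. It would also spare the two steps of the acid chloride branch.
- Weak points: A4 already contains the whole core and all three stereocentres, so the road solves none of the main problems. Two Lewis acid treatments meet four trisubstituted alkenes and a vinylogous ester. A5 is a reluctant, reversible diene. The opening of A6 must give the meta and not the ortho phenol. A propynoyl group is harder to put on C3 than an aroyl group.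
- Comparison: the chosen plan sets against the two spared steps that its branch lies off the longest linear sequence and that the silyl group leaves in the final hydrolysis at no extra cost.

Alternative 3: Ring A is cut at C4–C5 and C1–C9. The enolate of cyclopentanone A8 would open diketene A9 at C5, and the released acetoacetyl terminus would add to the C9 ketone to give the fused hydroxy dione A10; a 1,2-shift of C8 from C9 to C1 would then give the bridged skeleton.
- Merits: ring A arrives with both oxygens at C2 and C4 in one step. Here it is better than the chosen plan, which needs the allylic oxidation of step 8, one of its less certain steps.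
- Weak points: the enolate must be C-acylated, not O-acylated, at a carbon that becomes quaternary. The aldol closure uses the least nucleophilic carbon onto a ketone beside the gem-dimethyl group. The ring expansion needs a leaving group on C1 next to the C2 carbonyl and the migration of a quaternary carbon. C1 is left without its prenyl group, and C7 carries oxygen, so the chain and its configuration are still to come. Absolute configuration rests on an enantioenriched A8.
- Comparison: the chosen plan sets against the extra oxidation step that it needs no skeletal rearrangement and that its chirality comes from a catalyst acting on an achiral precursor.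

Key step: step 7

**Remarks before the steps.**
- Both antipodes of the bis(oxazoline) in step 7 are commercially available. The sense of induction is to be checked in a first run, and the ligand antipode that furnishes 13 is used.
- Assumption: 30 is drawn as its C4 enol; the enol tautomers interconvert freely.
- Endo at C7 means on the face of ring B that carries C2 and C4; exo means on the face of the bridgehead substituents.

## Steps

Step 1
Reactants: 1 1,3-dimethoxybenzene
Product: 2 1,5-dimethoxycyclohexa-1,4-diene
Conditions: Li, NH3 (l), THF, t-BuOH, −78 to −33 °C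
Reagents that add atoms: none
Why: Birch reduction; the methoxy-bearing carbons stay sp2, so the unconjugated bis(enol ether) is formed and no stereocentre arises.

Step 2
Reactants: 2 1,5-dimethoxycyclohexa-1,4-diene; 3 prenyl bromide (1-bromo-3-methylbut-2-ene)
Product: 4 1,5-dimethoxy-6-(3-methylbut-2-enyl)cyclohexa-1,4-diene
Conditions: t-BuLi, THF, −78 °C; then 3, DMPU, −78 to 0 °C
Reagents that add atoms: none
Why: The CH2 between the two enol ether carbons is the most acidic site, and the chelated lithium pentadienyl anion is alkylated at its central carbon (alkylation of a Birch-derived dienyl anion).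

Step 3
Reactants: 4 1,5-dimethoxy-6-(3-methylbut-2-enyl)cyclohexa-1,4-diene; 5 allyl bromoacetate
Product: 6 allyl 2-[2,6-dimethoxy-1-(3-methylbut-2-enyl)cyclohexa-2,5-dien-1-yl]acetate
Conditions: t-BuLi, THF, −78 °C; anion added to 5 (1.5 equiv), THF, −78 °C
Reagents that add atoms: none
Why: A second lithiation at the same carbon and SN2 displacement on the α-bromo ester build the quaternary carbon and restore the mirror plane, so 6 is achiral; inverse addition at −78 °C keeps substitution ahead of proton transfer.

Step 4
Reactants: 6 allyl 2-[2,6-dimethoxy-1-(3-methylbut-2-enyl)cyclohexa-2,5-dien-1-yl]acetate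
Product: 8 allyl 2-[2,6-dimethoxy-1-(3-methylbut-2-enyl)cyclohexa-2,5-dien-1-yl]-2-methylpropanoate, via monomethyl ester 7 (not isolated)
Conditions: LiN(i-Pr)2, THF, −78 °C, MeI; then LiN(i-Pr)2, DMPU, MeI, −78 to −40 °C
Reagents that add atoms: iodomethane, CI
Why: Two ester enolate methylations at the only enolizable carbon; iodomethane is small enough for the crowded second alkylation, and keeping the enolate below −40 °C avoids Ireland–Claisen-type rearrangement of the allyl ester.

Step 5
Reactants: 8 allyl 2-[2,6-dimethoxy-1-(3-methylbut-2-enyl)cyclohexa-2,5-dien-1-yl]-2-methylpropanoate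
Product: 9 sodium 2-[2,6-dimethoxy-1-(3-methylbut-2-enyl)cyclohexa-2,5-dien-1-yl]-2-methylpropanoate
Conditions: Pd(PPh3)4 (2 mol %), sodium 2-ethylhexanoate (1.1 equiv), THF–EtOAc, rt
Reagents that add atoms: sodium 2-ethylhexanoate, CCCCC(CC)C(=O)[O-].[Na+]
Why: Tsuji–Trost deallylation; zerovalent palladium ionizes the O–allyl bond and 2-ethylhexanoate takes up the allyl group, so the hindered carbonyl is not attacked, no acid meets the enol ethers, and the sodium counter-ion of the reagent delivers the acid directly as its salt, which cannot add to an enol ether.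

Step 6
Reactants: 9 sodium 2-[2,6-dimethoxy-1-(3-methylbut-2-enyl)cyclohexa-2,5-dien-1-yl]-2-methylpropanoate
Product: 11 1-diazo-3-[2,6-dimethoxy-1-(3-methylbut-2-enyl)cyclohexa-2,5-dien-1-yl]-3-methylbutan-2-one, via acyl chloride 10 (not isolated)
Conditions: (COCl)2 (1.05 equiv), DMF (cat.), CH2Cl2, −20 °C; then CH2N2 (excess), Et2O, 0 °C to rt
Reagents that add atoms: diazomethane, C=[N+]=[N-]
Why: Acylation of diazomethane by an acid chloride (first stage of the Arndt–Eistert sequence); the carboxylate salt gives the chloride without free HCl, excess diazomethane takes up the HCl of the acylation, and the quaternary α-carbon excludes ketene formation.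

Step 7
Reactants: 11 1-diazo-3-[2,6-dimethoxy-1-(3-methylbut-2-enyl)cyclohexa-2,5-dien-1-yl]-3-methylbutan-2-one
Product: 13 2-methoxy-8,8-dimethyl-1-(3-methylbut-2-enyl)bicyclo[3.3.1]non-2-ene-7,9-dione (bridgehead configuration of 30), via methoxycyclopropyl ketone 12 (not isolated)
Conditions: (CuOTf)2·C6H6 (5 mol %), 2,2'-(propane-2,2-diyl)bis(4-tert-butyl-4,5-dihydrooxazole) (12 mol %, the enantiomer that delivers 13), toluene, rt, slow addition of 11; then MgI2 (1.5 equiv) in Et2O, same flask, 0 °C; aq. NaHCO3
Reagents that add atoms: none
Why: Loss of N2 at monovalent copper gives an electrophilic carbenoid at C6 that adds across the enol ether C5=C9 in an intramolecular [2+1] cycloaddition, the closest known type being the copper–bis(oxazoline) catalysed intramolecular cyclopropanation of α-diazo ketones onto dienyl enol ethers followed by Lewis acid opening of the resulting alkoxycyclopropyl ketone. This closes the cyclopropane and, through the tether C7–C8–C1, the five-membered ketone ring of 12 in the bicyclo[3.1.0]hexanone mode. MgI2 then binds the C7 carbonyl, the C9 methoxy lone pair expels the C6–C9 bond of the vicinal donor–acceptor pair, iodide removes the methyl group of the oxocarbenium ion as iodomethane and the magnesium enolate is protonated on work-up, so the five-membered ring is enlarged to the six-membered ring B with C5–C6 kept and C9 freed as the ketone. The chiral ligand makes the carbenoid choose one of the two enantiotopic enol ethers, and this single choice fixes C1 and C5 together because the short tether can only reach C5 cis to itself; the C6 and C9 centres of 12 disappear on opening. The enol ether is preferred over the prenyl alkene because it is more electron-rich and gives the smaller ring, copper carbenoids insert reluctantly into allylic C–H bonds, and the gem-dimethyl group favours the folded conformer. The second enol ether survives because no protic acid or water is present before the basic quench, and the C5–C6 and C5–C9 bonds are not cleaved because neither lies between donor and acceptor.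

Step 8
Reactants: 13 2-methoxy-8,8-dimethyl-1-(3-methylbut-2-enyl)bicyclo[3.3.1]non-2-ene-7,9-dione
Product: 14 2-methoxy-8,8-dimethyl-1-(3-methylbut-2-enyl)bicyclo[3.3.1]non-2-ene-4,7,9-trione
Conditions: t-BuOOH (5 equiv, in decane), Pd(OH)2/C (5 mol %), K2CO3, CH2Cl2, 0 °C to rt
Reagents that add atoms: tert-butyl hydroperoxide, CC(C)(C)OO
Why: Allylic C–H oxidation by a tert-butylperoxyl radical chain; abstraction at C4 gives an allyl radical stabilized by the C2 methoxy group, the C4 peroxide collapses to the ketone by Kornblum–DeLaMare fragmentation, and the single prenyl group offers less activated allylic hydrogens.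

Step 9
Reactants: 14 2-methoxy-8,8-dimethyl-1-(3-methylbut-2-enyl)bicyclo[3.3.1]non-2-ene-4,7,9-trione
Product: 15 2-methoxy-8,8-dimethyl-1-(3-methylbut-2-enyl)-4,9-dioxobicyclo[3.3.1]nona-2,6-dien-7-yl trifluoromethanesulfonate
Conditions: KN(SiMe3)2 (1.05 equiv), THF, −78 °C; PhNTf2, −78 to 0 °C
Reagents that add atoms: N-phenylbis(trifluoromethanesulfonimide), O=S(=O)(N(c1ccccc1)S(=O)(=O)C(F)(F)F)C(F)(F)F
Why: Kinetic enolate O-sulfonylation; only the C7 ketone can form a conjugated enolate (toward C6), since C8 and C1 are quaternary and the bridgehead H-5 could give only a non-conjugated carbanion (Bredt's rule) that one equivalent of the silylamide at −78 °C does not generate in competition with H-6.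

Step 10
Reactants: 15 2-methoxy-8,8-dimethyl-1-(3-methylbut-2-enyl)-4,9-dioxobicyclo[3.3.1]nona-2,6-dien-7-yl trifluoromethanesulfonate
Product: 16 2-methoxy-8,8-dimethyl-1-(3-methylbut-2-enyl)-7-[(trimethylsilyl)methyl]bicyclo[3.3.1]nona-2,6-diene-4,9-dione
Conditions: Me3SiCH2ZnCl (from Me3SiCH2MgCl and ZnCl2), Pd(PPh3)4 (5 mol %), THF, rt to 45 °C
Reagents that add atoms: (trimethylsilyl)methylzinc chloride, C[Si](C)(C)C[Zn]Cl
Why: Negishi coupling of an alkenyl triflate with a silylmethyl zinc reagent gives the allylsilane; zinc is used in place of magnesium because it does not add to the C9 ketone or the vinylogous ester.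

Step 11
Reactants: 16 2-methoxy-8,8-dimethyl-1-(3-methylbut-2-enyl)-7-[(trimethylsilyl)methyl]bicyclo[3.3.1]nona-2,6-diene-4,9-dione
Product: 17 2-methoxy-8,8-dimethyl-7-methylidene-1-(3-methylbut-2-enyl)bicyclo[3.3.1]non-2-ene-4,9-dione
Conditions: CF3CO2H (2 equiv), CH2Cl2, 0 °C, 15 min; aq. NaHCO3
Reagents that add atoms: none
Why: Protodesilylation of an allylsilane (SE2'); the proton adds to C6, the β-silyl cation at C7 loses silicon and the double bond ends exocyclic, a path far faster than protonation of the prenyl or methylidene alkenes.

Step 12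
Reactants: 17 2-methoxy-8,8-dimethyl-7-methylidene-1-(3-methylbut-2-enyl)bicyclo[3.3.1]non-2-ene-4,9-dione; 3 prenyl bromide
Product: 18 2-methoxy-8,8-dimethyl-7-methylidene-1,5-bis(3-methylbut-2-enyl)bicyclo[3.3.1]non-2-ene-4,9-dione
Conditions: LiN(i-Pr)2 (1.3 equiv), THF, −78 °C; then 3, −78 to −30 °C
Reagents that add atoms: none
Why: Bridgehead lithiation and alkylation, established for vinylogous esters of this ring system; with the C7 ketone gone, H-5 between the C4 and C9 carbonyls is the most acidic hydrogen and is removed before the vinylic H-3, and substitution at a bridgehead can only retain configuration.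

Step 13
Reactants: 19 6-methylhept-5-en-2-one
Product: 21 6-methylhept-5-en-1-yne, via enol phosphate 20 (not isolated)
Conditions: LiN(i-Pr)2 (1.05 equiv), THF, −78 °C; ClP(O)(OEt)2, −78 °C to rt; then LiN(i-Pr)2 (2.3 equiv), −78 °C to rt
Reagents that add atoms: none
Why: The kinetic methyl enolate is trapped as its enol phosphate, and base-induced elimination of phosphate gives the terminal alkyne (methyl ketone to alkyne conversion).

Step 14
Reactants: 21 6-methylhept-5-en-1-yne
Product: 23 (E)-1-iodo-2,6-dimethylhepta-1,5-diene, via alkenylalane 22 (not isolated)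
Conditions: Me3Al (2 equiv), Cp2ZrCl2 (0.25 equiv), CH2Cl2, rt; then I2, THF, −30 to 0 °C
Reagents that add atoms: trimethylaluminium, C[Al](C)C; iodine, II
Why: Zirconium-catalysed carboalumination adds methyl and aluminium syn across the alkyne with aluminium at the terminus, and iodinolysis with retention gives the E iodide; the trisubstituted alkene does not react.

Step 15
Reactants: 18 2-methoxy-8,8-dimethyl-7-methylidene-1,5-bis(3-methylbut-2-enyl)bicyclo[3.3.1]non-2-ene-4,9-dione; 23 (E)-1-iodo-2,6-dimethylhepta-1,5-diene
Product: 25 7-endo-geranyl-2-methoxy-8,8-dimethyl-1,5-bis(3-methylbut-2-enyl)bicyclo[3.3.1]non-2-ene-4,9-dione, via B-alkyl borane 24 (not isolated)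
Conditions: 9-BBN-H (1.2 equiv), THF, rt; then 23, PdCl2(dppf) (5 mol %), AsPh3, Cs2CO3, DMF–H2O, rt
Reagents that add atoms: none
Why: Hydroboration and B-alkyl Suzuki–Miyaura coupling; 9-BBN-H adds to the only 1,1-disubstituted alkene in preference to the prenyl groups and the hindered carbonyls and approaches C7 from the exo face because the endo face is closed by ring A, so H-7 ends exo and the chain endo; the coupling keeps the E geometry of 23.

Step 16
Reactants: 26 3-hydroxybenzoic acid
Product: 27 tert-butyldimethylsilyl 3-(tert-butyldimethylsilyloxy)benzoate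
Conditions: t-BuMe2SiCl (2.3 equiv), imidazole, DMF, rt
Reagents that add atoms: tert-butyldimethylsilyl chloride, CC(C)(C)[Si](C)(C)Cl
Why: Silylation of phenol and carboxyl groups under imidazole catalysis.

Step 17
Reactants: 27 tert-butyldimethylsilyl 3-(tert-butyldimethylsilyloxy)benzoate
Product: 28 3-(tert-butyldimethylsilyloxy)benzoyl chloride
Conditions: (COCl)2, DMF (cat.), CH2Cl2, 0 °C to rt
Reagents that add atoms: oxalyl chloride, O=C(Cl)C(=O)Cl
Why: Silyl esters are converted directly into acid chlorides by the chloroiminium reagent under neutral conditions, which the aryl silyl ether survives.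

Step 18
Reactants: 25 7-endo-geranyl-2-methoxy-8,8-dimethyl-1,5-bis(3-methylbut-2-enyl)bicyclo[3.3.1]non-2-ene-4,9-dione; 28 3-(tert-butyldimethylsilyloxy)benzoyl chloride
Product: 29 3-[3-(tert-butyldimethylsilyloxy)benzoyl]-7-endo-geranyl-2-methoxy-8,8-dimethyl-1,5-bis(3-methylbut-2-enyl)bicyclo[3.3.1]non-2-ene-4,9-dione
Conditions: lithium 2,2,6,6-tetramethylpiperidide, THF, −78 °C; then 28, −78 to −40 °C
Reagents that add atoms: none
Why: Vinylic lithiation at C3, the only acidic C–H left and flanked by the methoxy carbon and the C4 carbonyl, followed by C-acylation with the acid chloride; established for vinylogous esters of this ring system.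

Step 19
Reactants: 29 3-[3-(tert-butyldimethylsilyloxy)benzoyl]-7-endo-geranyl-2-methoxy-8,8-dimethyl-1,5-bis(3-methylbut-2-enyl)bicyclo[3.3.1]non-2-ene-4,9-dione
Product: 30 target compound
Conditions: LiOH, 1,4-dioxane–H2O, 90 °C; then aq. NaH2PO4
Reagents that add atoms: lithium hydroxide, [Li+].[OH-]
Why: Hydroxide adds to C2 of the doubly activated vinylogous ester and expels methoxide (addition–elimination) and also cleaves the aryl silyl ether; the hindered C9 ketone resists retro-Claisen attack and no stereocentre is touched.

## Compound list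

1 | 1,3-dimethoxybenzene | COc1cccc(OC)c1 | starting material
2 | 1,5-dimethoxycyclohexa-1,4-diene | COC1=CCC=C(OC)C1 | intermediate
3 | prenyl bromide | CC(C)=CCBr | starting material
4 | 1,5-dimethoxy-6-(3-methylbut-2-enyl)cyclohexa-1,4-diene | COC1=CCC=C(OC)C1CC=C(C)C | intermediate
5 | allyl bromoacetate | C=CCOC(=O)CBr | starting material
6 | allyl 2-[2,6-dimethoxy-1-(3-methylbut-2-enyl)cyclohexa-2,5-dien-1-yl]acetate | COC1=CCC=C(OC)C1(CC=C(C)C)CC(=O)OCC=C | intermediate
7 | allyl 2-[2,6-dimethoxy-1-(3-methylbut-2-enyl)cyclohexa-2,5-dien-1-yl]propanoate (racemic) | COC1=CCC=C(OC)C1(CC=C(C)C)C(C)C(=O)OCC=C | intermediate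
8 | allyl 2-[2,6-dimethoxy-1-(3-methylbut-2-enyl)cyclohexa-2,5-dien-1-yl]-2-methylpropanoate | COC1=CCC=C(OC)C1(CC=C(C)C)C(C)(C)C(=O)OCC=C | intermediate
9 | sodium 2-[2,6-dimethoxy-1-(3-methylbut-2-enyl)cyclohexa-2,5-dien-1-yl]-2-methylpropanoate | COC1=CCC=C(OC)C1(CC=C(C)C)C(C)(C)C(=O)[O-].[Na+] | intermediate
10 | 2-[2,6-dimethoxy-1-(3-methylbut-2-enyl)cyclohexa-2,5-dien-1-yl]-2-methylpropanoyl chloride | COC1=CCC=C(OC)C1(CC=C(C)C)C(C)(C)C(=O)Cl | intermediate
11 | 1-diazo-3-[2,6-dimethoxy-1-(3-methylbut-2-enyl)cyclohexa-2,5-dien-1-yl]-3-methylbutan-2-one | COC1=CCC=C(OC)C1(CC=C(C)C)C(C)(C)C(=O)C=[N+]=[N-] | intermediate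
12 | methoxycyclopropyl ketone: skeleton of 13 with an added C6–C9 bond, methoxy on C9, cyclopropane C5–C6–C9 with H-5 and H-6 cis | COC1=CC[C@@H]2[C@@H]3C(=O)C(C)(C)[C@@]1(CC=C(C)C)[C@]23OC | intermediate
13 | 2-methoxy-8,8-dimethyl-1-(3-methylbut-2-enyl)bicyclo[3.3.1]non-2-ene-7,9-dione, bridgeheads as in 30 | O=C1C[C@@H]2C(=O)[C@@](CC=C(C)C)(C(OC)=CC2)C1(C)C | intermediate
14 | 2-methoxy-8,8-dimethyl-1-(3-methylbut-2-enyl)bicyclo[3.3.1]non-2-ene-4,7,9-trione | O=C1C[C@@H]2C(=O)[C@@](CC=C(C)C)(C(OC)=CC2=O)C1(C)C | intermediate
15 | 2-methoxy-8,8-dimethyl-1-(3-methylbut-2-enyl)-4,9-dioxobicyclo[3.3.1]nona-2,6-dien-7-yl trifluoromethanesulfonate | FC(F)(F)S(=O)(=O)OC1=C[C@@H]2C(=O)[C@@](CC=C(C)C)(C(OC)=CC2=O)C1(C)C | intermediate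
16 | 2-methoxy-8,8-dimethyl-1-(3-methylbut-2-enyl)-7-[(trimethylsilyl)methyl]bicyclo[3.3.1]nona-2,6-diene-4,9-dione | C[Si](C)(C)CC1=C[C@@H]2C(=O)[C@@](CC=C(C)C)(C(OC)=CC2=O)C1(C)C | intermediate
17 | 2-methoxy-8,8-dimethyl-7-methylidene-1-(3-methylbut-2-enyl)bicyclo[3.3.1]non-2-ene-4,9-dione | C=C1C[C@@H]2C(=O)[C@@](CC=C(C)C)(C(OC)=CC2=O)C1(C)C | intermediate
18 | 2-methoxy-8,8-dimethyl-7-methylidene-1,5-bis(3-methylbut-2-enyl)bicyclo[3.3.1]non-2-ene-4,9-dione | C=C1C[C@]2(CC=C(C)C)C(=O)[C@@](CC=C(C)C)(C(OC)=CC2=O)C1(C)C | intermediate
19 | 6-methylhept-5-en-2-one | CC(=O)CCC=C(C)C | starting material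
20 | diethyl 6-methylhepta-1,5-dien-2-yl phosphate | C=C(CCC=C(C)C)OP(=O)(OCC)OCC | intermediate
21 | 6-methylhept-5-en-1-yne | C#CCCC=C(C)C | intermediate
22 | (E)-(2,6-dimethylhepta-1,5-dienyl)dimethylalane | C[Al](C)/C=C(\C)CCC=C(C)C | intermediate
23 | (E)-1-iodo-2,6-dimethylhepta-1,5-diene | I/C=C(\C)CCC=C(C)C | intermediate
24 | 18 with H-7 exo and a 7-endo (9-borabicyclo[3.3.1]nonan-9-yl)methyl group in place of the methylidene | C(B1C2CCCC1CCC2)[C@H]1C[C@]2(CC=C(C)C)C(=O)[C@@](CC=C(C)C)(C(OC)=CC2=O)C1(C)C | intermediate
25 | 7-endo-geranyl-2-methoxy-8,8-dimethyl-1,5-bis(3-methylbut-2-enyl)bicyclo[3.3.1]non-2-ene-4,9-dione | CC(C)=CCC/C(C)=C/C[C@H]1C[C@]2(CC=C(C)C)C(=O)[C@@](CC=C(C)C)(C(OC)=CC2=O)C1(C)C | intermediate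
26 | 3-hydroxybenzoic acid | O=C(O)c1cccc(O)c1 | starting material
27 | tert-butyldimethylsilyl 3-(tert-butyldimethylsilyloxy)benzoate | CC(C)(C)[Si](C)(C)OC(=O)c1cccc(O[Si](C)(C)C(C)(C)C)c1 | intermediate
28 | 3-(tert-butyldimethylsilyloxy)benzoyl chloride | O=C(Cl)c1cccc(O[Si](C)(C)C(C)(C)C)c1 | intermediate
29 | 3-[3-(tert-butyldimethylsilyloxy)benzoyl]-7-endo-geranyl-2-methoxy-8,8-dimethyl-1,5-bis(3-methylbut-2-enyl)bicyclo[3.3.1]non-2-ene-4,9-dione | CC(C)=CCC/C(C)=C/C[C@H]1C[C@]2(CC=C(C)C)C(=O)[C@@](CC=C(C)C)(C(OC)=C(C(=O)c3cccc(O[Si](C)(C)C(C)(C)C)c3)C2=O)C1(C)C | intermediate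
30 | target: 7-endo-geranyl-4-hydroxy-3-(3-hydroxybenzoyl)-8,8-dimethyl-1,5-bis(3-methylbut-2-enyl)bicyclo[3.3.1]non-3-ene-2,9-dione | CC(C)=CCC/C(C)=C/C[C@H]1C[C@]2(CC=C(C)C)C(=O)[C@@](CC=C(C)C)(C(=O)C(C(=O)c3cccc(O)c3)=C2O)C1(C)C | target

## Step count and least certain steps

Total: 19 steps. Longest linear sequence: 15 steps (steps 1 to 12, then 15, 18 and 19). Steps 13 and 14 and steps 16 and 17 are two-step side branches.

**Step 7 (key step).** The most likely failure is weak discrimination between the two enantiotopic enol ethers, because a simple keto carbenoid binds copper through one point only; C–H insertion into the prenyl CH2 is a lesser risk. The fallback uses the keto sulfone carbenoid, the substrate class for which this catalysis is best established. It sets out from 9 by way of acyl chloride 10. Treatment of 10 with PhSO2CH2Li (2.2 equiv) gives 3-[2,6-dimethoxy-1-(3-methylbut-2-enyl)cyclohexa-2,5-dien-1-yl]-3-methyl-1-(phenylsulfonyl)butan-2-one F1. Diazo transfer with 4-acetamidobenzenesulfonyl azide and Et3N gives the diazo keto sulfone F2. The same (CuOTf)2·C6H6 and bis(oxazoline) catalyst, now chelated by two oxygens, should give the sulfonyl cyclopropane F3, the ligand enantiomer being selected for this product. MgI2 opens F3 to the 6-phenylsulfonyl dione F4 (C6 epimers), and SmI2 in THF–MeOH at −78 °C removes the sulfonyl group. The fallback returns to the route at 13.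

**Step 3.** Proton transfer from the bromoacetate to the strongly basic tertiary dienyl anion, attack at the ester carbonyl, or alkylation at a ring terminus can each take over. The fallback builds the quaternary carbon by reductive alkylation instead and sets out from 1. Ortho-lithiation of 1 with n-BuLi and carboxylation gives 2,6-dimethoxybenzoic acid F5. Birch reductive alkylation of F5 (Li, NH3, THF, t-BuOH; then 3) gives 2,6-dimethoxy-1-(3-methylbut-2-enyl)cyclohexa-2,5-diene-1-carboxylic acid F6. Its sodium salt with (COCl)2 and then CH2N2 gives the diazo ketone F7, and Wolff rearrangement (PhCO2Ag, Et3N, allyl alcohol) completes an Arndt–Eistert homologation. The fallback returns to the route at 6.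

**Step 4.** The second enolization and methylation beside the quaternary C1 may stall, and on warming the allyl ester enolate may rearrange. The fallback removes the allyl group first and sets out from 6. Deallylation as in step 5 gives sodium 2-[2,6-dimethoxy-1-(3-methylbut-2-enyl)cyclohexa-2,5-dien-1-yl]acetate F8. The carboxylate enolate (LiN(i-Pr)2, THF–DMPU, 0 °C) is methylated with MeI to the propanoate salt F9, and a second cycle follows; carboxylate enolates are more nucleophilic and cannot undergo the [3,3] shift. After NaHCO3 work-up the fallback returns to the route at 9.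

**Step 8.** Radical attack on the allylic positions of the prenyl group or on the enol ether double bond may compete with abstraction at C4. The fallback introduces the C4 oxygen by polar chemistry and sets out from 13. Dilute aqueous HCl in THF gives 8,8-dimethyl-1-(3-methylbut-2-enyl)bicyclo[3.3.1]nonane-2,7,9-trione F10. IBX in DMSO dehydrogenates only ring A, since the C7 ketone would need a bridgehead alkene, and gives the enetrione F11. Wacker-type oxidation of the enone (Na2PdCl4, t-BuOOH, AcOH–H2O) gives the 2,4,7,9-tetraone F12. Methylation with Me3SiCHN2 in MeOH gives 14 together with its regioisomer, the 4-methoxy-3-ene-2,7,9-trione F13, which is separated and hydrolysed back to F12 with LiOH. The fallback returns to the route at 14.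

**Step 15.** Transmetalation of the β-branched alkylborane may be slow enough for protodeboronation to compete, excess borane may reduce the C4 carbonyl, and exo-face selectivity may erode beside the C8 methyl groups. The fallback separates hydroboration from coupling and sets out from 24, made with 1.1 equiv of 9-BBN-H. Oxidation with NaBO3 gives the 7-endo hydroxymethyl compound F14, the stage at which a C7 epimer is most easily removed. I2, PPh3 and imidazole (Appel reaction) give the iodide F15. Zinc dust with LiCl gives the alkylzinc iodide F16, and Negishi coupling with 23 under PdCl2(dppf) forms the same C1'–C2' bond. The fallback returns to the route at 25.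

## Further compounds

F1 | step 7 | 3-[2,6-dimethoxy-1-(3-methylbut-2-enyl)cyclohexa-2,5-dien-1-yl]-3-methyl-1-(phenylsulfonyl)butan-2-one | COC1=CCC=C(OC)C1(CC=C(C)C)C(C)(C)C(=O)CS(=O)(=O)c1ccccc1
F2 | step 7 | 1-diazo-3-[2,6-dimethoxy-1-(3-methylbut-2-enyl)cyclohexa-2,5-dien-1-yl]-3-methyl-1-(phenylsulfonyl)butan-2-one | COC1=CCC=C(OC)C1(CC=C(C)C)C(C)(C)C(=O)C(=[N+]=[N-])S(=O)(=O)c1ccccc1
F3 | step 7 | 6-phenylsulfonyl analogue of 12 | COC1=CC[C@@H]2[C@]3(S(=O)(=O)c4ccccc4)C(=O)C(C)(C)[C@@]1(CC=C(C)C)[C@]23OC
F4 | step 7 | 6-phenylsulfonyl analogue of 13 (C6 epimers) | O=C1C(S(=O)(=O)c3ccccc3)[C@@H]2C(=O)[C@@](CC=C(C)C)(C(OC)=CC2)C1(C)C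
F5 | step 3 | 2,6-dimethoxybenzoic acid | COc1cccc(OC)c1C(=O)O
F6 | step 3 | 2,6-dimethoxy-1-(3-methylbut-2-enyl)cyclohexa-2,5-diene-1-carboxylic acid | COC1=CCC=C(OC)C1(CC=C(C)C)C(=O)O
F7 | step 3 | 2-diazo-1-[2,6-dimethoxy-1-(3-methylbut-2-enyl)cyclohexa-2,5-dien-1-yl]ethanone | COC1=CCC=C(OC)C1(CC=C(C)C)C(=O)C=[N+]=[N-]
F8 | step 4 | sodium 2-[2,6-dimethoxy-1-(3-methylbut-2-enyl)cyclohexa-2,5-dien-1-yl]acetate | COC1=CCC=C(OC)C1(CC=C(C)C)CC(=O)[O-].[Na+]
F9 | step 4 | sodium 2-[2,6-dimethoxy-1-(3-methylbut-2-enyl)cyclohexa-2,5-dien-1-yl]propanoate (racemic) | COC1=CCC=C(OC)C1(CC=C(C)C)C(C)C(=O)[O-].[Na+]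
F10 | step 8 | 8,8-dimethyl-1-(3-methylbut-2-enyl)bicyclo[3.3.1]nonane-2,7,9-trione | O=C1C[C@@H]2C(=O)[C@@](CC=C(C)C)(C(=O)CC2)C1(C)C
F11 | step 8 | 8,8-dimethyl-1-(3-methylbut-2-enyl)bicyclo[3.3.1]non-3-ene-2,7,9-trione | O=C1C[C@@H]2C(=O)[C@@](CC=C(C)C)(C(=O)C=C2)C1(C)C
F12 | step 8 | 8,8-dimethyl-1-(3-methylbut-2-enyl)bicyclo[3.3.1]nonane-2,4,7,9-tetraone | O=C1C[C@@H]2C(=O)[C@@](CC=C(C)C)(C(=O)CC2=O)C1(C)C
F13 | step 8 | 4-methoxy-8,8-dimethyl-1-(3-methylbut-2-enyl)bicyclo[3.3.1]non-3-ene-2,7,9-trione | O=C1C[C@@H]2C(=O)[C@@](CC=C(C)C)(C(=O)C=C2OC)C1(C)C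
F14 | step 15 | 7-endo-(hydroxymethyl)-2-methoxy-8,8-dimethyl-1,5-bis(3-methylbut-2-enyl)bicyclo[3.3.1]non-2-ene-4,9-dione | OC[C@H]1C[C@]2(CC=C(C)C)C(=O)[C@@](CC=C(C)C)(C(OC)=CC2=O)C1(C)C
F15 | step 15 | 7-endo-(iodomethyl)-2-methoxy-8,8-dimethyl-1,5-bis(3-methylbut-2-enyl)bicyclo[3.3.1]non-2-ene-4,9-dione | IC[C@H]1C[C@]2(CC=C(C)C)C(=O)[C@@](CC=C(C)C)(C(OC)=CC2=O)C1(C)C
F16 | step 15 | alkylzinc iodide from F15 | I[Zn]C[C@H]1C[C@]2(CC=C(C)C)C(=O)[C@@](CC=C(C)C)(C(OC)=CC2=O)C1(C)C
A1 | alternative 1 | 3-(3-methylbut-2-enyl)-2-(triisopropylsilyloxy)buta-1,3-diene | C=C(O[Si](C(C)C)(C(C)C)C(C)C)C(=C)CC=C(C)C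
A2 | alternative 1 | 3-(3-methylbut-2-enoyl)oxazolidin-2-one | CC(C)=CC(=O)N1CCOC1=O
A3 | alternative 1 | ring B silyl enol ether with the C7 acyl oxazolidinone | O=C(N2CCOC2=O)[C@H]1CC(CC=C(C)C)=C(O[Si](C(C)C)(C(C)C)C(C)C)CC1(C)C
A4 | alternative 2 | C3 propynoyl ketone of the fully substituted core as its C4 methyl enol ether | CC(C)=CCC/C(C)=C/C[C@H]1C[C@]2(CC=C(C)C)C(=O)[C@@](CC=C(C)C)(C(=O)C(C(=O)C#C)=C2OC)C1(C)C
A5 | alternative 2 | furan | c1ccoc1
A6 | alternative 2 | 7-oxanorbornadienyl ketone adduct (mixture at the new bridgeheads) | CC(C)=CCC/C(C)=C/C[C@H]1C[C@]2(CC=C(C)C)C(=O)[C@@](CC=C(C)C)(C(=O)C(C(=O)C3=CC4OC3C=C4)=C2OC)C1(C)C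
A7 | alternative 2 | C4 methyl enol ether of 30 | CC(C)=CCC/C(C)=C/C[C@H]1C[C@]2(CC=C(C)C)C(=O)[C@@](CC=C(C)C)(C(=O)C(C(=O)c3cccc(O)c3)=C2OC)C1(C)C
A8 | alternative 3 | 3-(tert-butyldimethylsilyloxy)-2,2-dimethyl-5-(3-methylbut-2-enyl)cyclopentanone | CC(C)=CCC1C[C@@H](O[Si](C)(C)C(C)(C)C)C(C)(C)C1=O
A9 | alternative 3 | diketene | C=C1CC(=O)O1
A10 | alternative 3 | cis-fused ring A hydroxy dione on the cyclopentane | O=C1CC(=O)[C@]2(CC=C(C)C)C[C@@H](O[Si](C)(C)C(C)(C)C)C(C)(C)[C@]2(O)C1
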